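**Strategy.** Ring B is made last, on a ring A that is already complete. The disconnection cuts ring B into a four-carbon vinylketene (C4', C1', C6', C5') and a two-carbon ynol ether (C2', C3'). One thermal cascade forms C1'–C2' and C3'–C4', closes C4'–C5' and aromatises. It exploits the feature that ring B carries oxygen at C2' and methyl at C3' side by side, between the benzylic C1' and the C4' oxygen, with C5' left open for the acetyl group. The precursor is a 3-benzyloxycyclobut-2-enone that holds the fully substituted, benzyl-protected ring A on C2 through the methylene bridge.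

Key step: step 12

Remark: ring A is numbered C1 (butanoyl), C2 (OH), C3 (CH3), C4 (OCH3), C5 (bridge), C6 (OH); ring B is numbered C1' (bridge), C2' (OH), C3' (CH3), C4' (OH), C5' (acetyl), C6' (OH). The target has no stereocentre. Ketene is not sold and is assumed to be generated from acetone (step 9).

Step 1
Reactants: 1 2-methylphloroglucinol (2-methylbenzene-1,3,5-triol)
Product: 2 1-(2,4,6-trihydroxy-3-methylphenyl)butan-1-one
Conditions: n-PrCOCl, AlCl3, PhNO2, rt to 60 °C; ice, aq. HCl
Reagents that add atoms: butanoyl chloride, CCCC(=O)Cl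
Why: Friedel–Crafts acylation of a phloroglucinol; the two free ring carbons of 1 are equivalent and the first acyl group deactivates the ring, so a single ketone should form.

Step 2
Reactants: 2 1-(2,4,6-trihydroxy-3-methylphenyl)butan-1-one
Product: 3 1-(2,6-dihydroxy-4-methoxy-3-methylphenyl)butan-1-one
Conditions: Me2SO4 (1.0 equiv), K2CO3 (1.0 equiv), acetone, rt
Reagents that add atoms: dimethyl sulfate, COS(=O)(=O)OC
Why: Williamson O-methylation with limiting base and electrophile should take the C4 hydroxyl, which is para to the ketone, the most acidic, and the only one unable to hydrogen-bond to the carbonyl group.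

Step 3
Reactants: 3 1-(2,6-dihydroxy-4-methoxy-3-methylphenyl)butan-1-one
Product: 4 3-butanoyl-2,4-dihydroxy-6-methoxy-5-methylbenzaldehyde
Conditions: Cl2CHOMe, TiCl4, CH2Cl2, −10 °C to rt; aq. HCl
Reagents that add atoms: dichloromethyl methyl ether, COC(Cl)Cl; water, O
Why: Rieche formylation at C5, the only unsubstituted ring carbon, activated by the flanking OH and OMe; the method is established for acylphloroglucinols and avoids the attack of chloroiminium reagents on o-hydroxyaryl ketones.

Step 4
Reactants: 4 3-butanoyl-2,4-dihydroxy-6-methoxy-5-methylbenzaldehyde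
Product: 5 2,4-bis(benzyloxy)-3-butanoyl-6-methoxy-5-methylbenzaldehyde
Conditions: BnBr (2.5 equiv), K2CO3, DMF, 60 °C
Reagents that add atoms: benzyl bromide, BrCc1ccccc1
Why: Williamson etherification of both chelated but acidic phenols; the ring is fully substituted, so C-benzylation cannot compete.

Step 5
Reactants: 5 2,4-bis(benzyloxy)-3-butanoyl-6-methoxy-5-methylbenzaldehyde
Product: 6 1-[2,6-bis(benzyloxy)-3-(hydroxymethyl)-4-methoxy-5-methylphenyl]butan-1-one
Conditions: NaBH4 (0.5 equiv), THF–MeOH, −20 °C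
Reagents that add atoms: none
Why: Chemoselective borohydride reduction; the aldehyde should react far faster than the ketone, which is twisted out of conjugation and shielded by two ortho benzyloxy groups.

Step 6
Reactants: 6 1-[2,6-bis(benzyloxy)-3-(hydroxymethyl)-4-methoxy-5-methylphenyl]butan-1-one
Product: 7 1-[2,6-bis(benzyloxy)-3-(bromomethyl)-4-methoxy-5-methylphenyl]butan-1-one
Conditions: PBr3 (0.4 equiv), Et2O, 0 °C; cold aq. NaHCO3; used crude at once
Reagents that add atoms: phosphorus tribromide, BrP(Br)Br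
Why: Bromination of an electron-rich benzylic alcohol by PBr3; ring A has no free carbon, so the labile bromide cannot alkylate itself.

Step 7
Reactants: 8 benzyl alcohol; 9 trichloroethylene
Product: 10 benzyl (E)-1,2-dichlorovinyl ether
Conditions: KH, THF, 0 °C; then Cl2C=CHCl, −50 °C to rt
Reagents that add atoms: none
Why: Elimination–addition of the potassium alkoxide of 8 on trichloroethylene, the standard entry to alkoxyacetylene precursors; anti addition should give the E enol ether.

Step 8
Reactants: 10 benzyl (E)-1,2-dichlorovinyl ether; 7 1-[2,6-bis(benzyloxy)-3-(bromomethyl)-4-methoxy-5-methylphenyl]butan-1-one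
Product: 14 1-{2,6-bis(benzyloxy)-3-[3-(benzyloxy)prop-2-yn-1-yl]-4-methoxy-5-methylphenyl}butan-1-one, via benzyl chloroethynyl ether 11 (not isolated), via lithium (benzyloxy)acetylide 12 (not isolated), via [(benzyloxy)ethynyl]zinc chloride 13 (not isolated)
Conditions: n-BuLi (2.0 equiv), THF, −78 to −40 °C; ZnCl2, −40 to 0 °C; 7, PdCl2[O(C6H4PPh2)2] (3 mol %), 0 °C to rt; product kept below 30 °C
Reagents that add atoms: none
Why: Dehydrochlorination and chlorine–lithium exchange give the lithium acetylide, which is moved to zinc so that the enolisable ring A ketone is tolerated; Negishi coupling of alkynylzinc halides with benzylic bromides runs at room temperature, below the onset of [3,3]-sigmatropic rearrangement of benzyl alkynyl ethers.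

Step 9
Reactants: 15 acetone
Product: 16 ketene
Conditions: ketene generator, acetone vapour over a glowing Ni–Cr filament (about 700 °C); gas stream led directly into step 10
Reagents that add atoms: none
Why: Thermal cracking of acetone to ketene and methane is the standard laboratory source of ketene gas.

Step 10
Reactants: 14 1-{2,6-bis(benzyloxy)-3-[3-(benzyloxy)prop-2-yn-1-yl]-4-methoxy-5-methylphenyl}butan-1-one; 16 ketene
Product: 17 3-(benzyloxy)-2-{[2,4-bis(benzyloxy)-3-butanoyl-6-methoxy-5-methylphenyl]methyl}cyclobut-2-en-1-one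
Conditions: 16 (excess, bubbled), CH2Cl2, 0 °C to rt
Reagents that add atoms: none
Why: [2+2] cycloaddition of ketene with a 1-alkoxyalkyne; the nucleophilic alkyne carbon bearing the benzylic CH2 bonds to the ketene carbonyl carbon, which puts the ring A methyl group on C2, the benzyloxy group on C3 and the ketene CH2 at C4.

Step 11
Reactants: 18 ethyl acetate
Product: 21 triisopropyl(prop-1-yn-1-yloxy)silane, via lithium 1,1-dibromoprop-1-en-2-olate 19 (not isolated), via lithium prop-1-yn-1-olate 20 (not isolated)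
Conditions: CH2Br2, lithium 2,2,6,6-tetramethylpiperidide (LiTMP), THF, −78 °C; n-BuLi, −78 °C to rt; i-Pr3SiCl, −78 °C to rt
Reagents that add atoms: dibromomethane, BrCBr; chlorotriisopropylsilane, CC(C)[Si](Cl)(C(C)C)C(C)C
Why: Kowalski ester homologation: addition of dibromomethyllithium, enolisation, bromine–lithium exchange and 1,2-shift give the ynolate, which the bulky silyl chloride should trap on oxygen.

Step 12
Reactants: 17 3-(benzyloxy)-2-{[2,4-bis(benzyloxy)-3-butanoyl-6-methoxy-5-methylphenyl]methyl}cyclobut-2-en-1-one; 21 triisopropyl(prop-1-yn-1-yloxy)silane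
Product: 26 1-[2,6-bis(benzyloxy)-3-({6-(benzyloxy)-4-hydroxy-3-methyl-2-[(triisopropylsilyl)oxy]phenyl}methyl)-4-methoxy-5-methylphenyl]butan-1-one, via vinylketene 22 (not isolated), via 4-vinylcyclobutenone 23 (not isolated), via dienylketene 24 (not isolated), via cyclohexa-2,4-dienone 25 (not isolated)
Conditions: 21 (2 equiv), toluene, 80 to 110 °C, sealed tube, argon
Reagents that add atoms: none
Why: Heating should open 17 by 4π electrocyclic cleavage of its C1–C4 bond to vinylketene 22, which adds the ynol ether in a [2+2] cycloaddition to give 23; a second 4π opening gives dienylketene 24, which closes to dienone 25 and tautomerises to phenol 26. This is the Danheiser benzannulation in its siloxyalkyne form, which delivers resorcinol monosilyl ethers. Ring B closes by a thermally allowed disrotatory 6π electrocyclisation that joins the former ketene carbon (C4') to the former cyclobutenone CH2 (C5'), after the [2+2] step has formed C4'–C3' and C1'–C2'. No stereocentre is created in 26; the quaternary carbon of 23 is transient and disappears on ring opening. The step needs one orientation of the ketene–alkyne addition, and the oxygen of 21 secures it by making the methyl-bearing carbon nucleophilic toward the ketene carbonyl carbon, so that methyl ends at C3' and the silyloxy group at C2'. The 6π closure needs the ketene and vinyl groups cis on the central double bond, which reversible opening of 23 can supply, and the unsubstituted CH2 of 17 provides the hydrogen at C5' for aromatisation.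

Step 13
Reactants: 26 1-[2,6-bis(benzyloxy)-3-({6-(benzyloxy)-4-hydroxy-3-methyl-2-[(triisopropylsilyl)oxy]phenyl}methyl)-4-methoxy-5-methylphenyl]butan-1-one
Product: 27 the C5'-iodo derivative of 26
Conditions: N-iodosuccinimide (1.05 equiv), CH2Cl2, −20 to 0 °C, dark
Reagents that add atoms: N-iodosuccinimide, O=C1CCC(=O)N1I
Why: Electrophilic aromatic iodination; C5' is the only unsubstituted ring carbon in the molecule and is activated by the ortho phenol, the ortho benzyloxy and the para silyloxy group.

Step 14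
Reactants: 27 the C5'-iodo derivative of 26
Product: 29 the C5'-acetyl derivative of 26, via 1-ethoxyvinyl arene 28 (not isolated)
Conditions: Bu3Sn–C(OEt)=CH2, Pd(PPh3)4 (5 mol %), CuI (10 mol %), toluene, 90 °C; then 1 M HCl, THF, rt
Reagents that add atoms: tributyl(1-ethoxyvinyl)stannane, CCCC[Sn](CCCC)(CCCC)C(=C)OCC; water, O
Why: Stille coupling with an acetyl anion equivalent, then mild hydrolysis of the enol ether; the neutral conditions spare the silyl ether, the benzyl ethers and the electron-rich diarylmethane, which a Lewis-acid acylation would endanger.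

Step 15
Reactants: 29 the C5'-acetyl derivative of 26
Product: 30 1-{3-[(3-acetyl-2-(benzyloxy)-4,6-dihydroxy-5-methylphenyl)methyl]-2,6-bis(benzyloxy)-4-methoxy-5-methylphenyl}butan-1-one
Conditions: Bu4NF, AcOH (1:1), THF, 0 °C
Reagents that add atoms: none
Why: Fluoride cleavage of the aryl silyl ether, driven by Si–F bond formation; the acetic acid buffer keeps the phenoxide from base-induced scrambling of the methylene bridge.

Step 16
Reactants: 30 1-{3-[(3-acetyl-2-(benzyloxy)-4,6-dihydroxy-5-methylphenyl)methyl]-2,6-bis(benzyloxy)-4-methoxy-5-methylphenyl}butan-1-one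
Product: 31 1-{3-[(3-acetyl-2,4,6-trihydroxy-5-methylphenyl)methyl]-2,6-dihydroxy-4-methoxy-5-methylphenyl}butan-1-one (target)
Conditions: H2 (1 atm), Pd/C, EtOAc–MeOH, rt; stopped after uptake of three equivalents
Reagents that add atoms: none
Why: Hydrogenolysis of the three aryl benzyl ethers over palladium on carbon; the chelated aryl ketones and the diarylmethane should survive at ambient pressure.

**Compound list**

1 | 2-methylphloroglucinol | Cc1c(O)cc(O)cc1O | starting material
2 | 1-(2,4,6-trihydroxy-3-methylphenyl)butan-1-one | CCCC(=O)c1c(O)c(C)c(O)cc1O | intermediate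
3 | 1-(2,6-dihydroxy-4-methoxy-3-methylphenyl)butan-1-one | CCCC(=O)c1c(O)c(C)c(OC)cc1O | intermediate
4 | 3-butanoyl-2,4-dihydroxy-6-methoxy-5-methylbenzaldehyde | CCCC(=O)c1c(O)c(C)c(OC)c(C=O)c1O | intermediate
5 | 2,4-bis(benzyloxy)-3-butanoyl-6-methoxy-5-methylbenzaldehyde | CCCC(=O)c1c(OCc2ccccc2)c(C)c(OC)c(C=O)c1OCc1ccccc1 | intermediate
6 | 1-[2,6-bis(benzyloxy)-3-(hydroxymethyl)-4-methoxy-5-methylphenyl]butan-1-one | CCCC(=O)c1c(OCc2ccccc2)c(C)c(OC)c(CO)c1OCc1ccccc1 | intermediate
7 | 1-[2,6-bis(benzyloxy)-3-(bromomethyl)-4-methoxy-5-methylphenyl]butan-1-one | CCCC(=O)c1c(OCc2ccccc2)c(C)c(OC)c(CBr)c1OCc1ccccc1 | intermediate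
8 | benzyl alcohol | OCc1ccccc1 | starting material
9 | trichloroethylene | ClC=C(Cl)Cl | starting material
10 | benzyl (E)-1,2-dichlorovinyl ether | Cl/C=C(/Cl)OCc1ccccc1 | intermediate
11 | benzyl chloroethynyl ether | ClC#COCc1ccccc1 | intermediate (not isolated)
12 | lithium (benzyloxy)acetylide | [Li]C#COCc1ccccc1 | intermediate (not isolated)
13 | [(benzyloxy)ethynyl]zinc chloride | Cl[Zn]C#COCc1ccccc1 | intermediate (not isolated)
14 | 1-{2,6-bis(benzyloxy)-3-[3-(benzyloxy)prop-2-yn-1-yl]-4-methoxy-5-methylphenyl}butan-1-one | CCCC(=O)c1c(OCc2ccccc2)c(C)c(OC)c(CC#COCc2ccccc2)c1OCc1ccccc1 | intermediate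
15 | acetone | CC(C)=O | starting material
16 | ketene | C=C=O | intermediate
17 | 3-(benzyloxy)-2-{[2,4-bis(benzyloxy)-3-butanoyl-6-methoxy-5-methylphenyl]methyl}cyclobut-2-en-1-one | CCCC(=O)c1c(OCc2ccccc2)c(C)c(OC)c(CC2=C(OCc3ccccc3)CC2=O)c1OCc1ccccc1 | intermediate (key-step precursor)
18 | ethyl acetate | CCOC(C)=O | starting material
19 | lithium 1,1-dibromoprop-1-en-2-olate | CC(O[Li])=C(Br)Br | intermediate (not isolated)
20 | lithium prop-1-yn-1-olate | CC#CO[Li] | intermediate (not isolated)
21 | triisopropyl(prop-1-yn-1-yloxy)silane | CC#CO[Si](C(C)C)(C(C)C)C(C)C | intermediate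
22 | 3-(benzyloxy)-2-{[2,4-bis(benzyloxy)-3-butanoyl-6-methoxy-5-methylphenyl]methyl}buta-1,3-dien-1-one (vinylketene) | CCCC(=O)c1c(OCc2ccccc2)c(C)c(OC)c(CC(=C=O)C(=C)OCc2ccccc2)c1OCc1ccccc1 | intermediate (not isolated)
23 | 4-[1-(benzyloxy)ethenyl]-4-{[2,4-bis(benzyloxy)-3-butanoyl-6-methoxy-5-methylphenyl]methyl}-2-methyl-3-[(triisopropylsilyl)oxy]cyclobut-2-en-1-one (racemic) | CCCC(=O)c1c(OCc2ccccc2)c(C)c(OC)c(CC2(C(=C)OCc3ccccc3)C(=O)C(C)=C2O[Si](C(C)C)(C(C)C)C(C)C)c1OCc1ccccc1 | intermediate (not isolated)
24 | (3E)-5-(benzyloxy)-4-{[2,4-bis(benzyloxy)-3-butanoyl-6-methoxy-5-methylphenyl]methyl}-2-methyl-3-[(triisopropylsilyl)oxy]hexa-1,3,5-trien-1-one (dienylketene, ketene and vinyl groups cis) | CCCC(=O)c1c(OCc2ccccc2)c(C)c(OC)c(C/C(C(=C)OCc2ccccc2)=C(\O[Si](C(C)C)(C(C)C)C(C)C)C(C)=C=O)c1OCc1ccccc1 | intermediate (not isolated)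
25 | 5-(benzyloxy)-4-{[2,4-bis(benzyloxy)-3-butanoyl-6-methoxy-5-methylphenyl]methyl}-2-methyl-3-[(triisopropylsilyl)oxy]cyclohexa-2,4-dien-1-one | CCCC(=O)c1c(OCc2ccccc2)c(C)c(OC)c(CC2=C(OCc3ccccc3)CC(=O)C(C)=C2O[Si](C(C)C)(C(C)C)C(C)C)c1OCc1ccccc1 | intermediate (not isolated)
26 | 1-[2,6-bis(benzyloxy)-3-({6-(benzyloxy)-4-hydroxy-3-methyl-2-[(triisopropylsilyl)oxy]phenyl}methyl)-4-methoxy-5-methylphenyl]butan-1-one | CCCC(=O)c1c(OCc2ccccc2)c(C)c(OC)c(Cc2c(O[Si](C(C)C)(C(C)C)C(C)C)c(C)c(O)cc2OCc2ccccc2)c1OCc1ccccc1 | intermediate (key-step product)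
27 | C5'-iodo derivative of 26 | CCCC(=O)c1c(OCc2ccccc2)c(C)c(OC)c(Cc2c(O[Si](C(C)C)(C(C)C)C(C)C)c(C)c(O)c(I)c2OCc2ccccc2)c1OCc1ccccc1 | intermediate
28 | C5'-(1-ethoxyethenyl) derivative of 26 | CCCC(=O)c1c(OCc2ccccc2)c(C)c(OC)c(Cc2c(O[Si](C(C)C)(C(C)C)C(C)C)c(C)c(O)c(C(=C)OCC)c2OCc2ccccc2)c1OCc1ccccc1 | intermediate (not isolated)
29 | C5'-acetyl derivative of 26 | CCCC(=O)c1c(OCc2ccccc2)c(C)c(OC)c(Cc2c(O[Si](C(C)C)(C(C)C)C(C)C)c(C)c(O)c(C(C)=O)c2OCc2ccccc2)c1OCc1ccccc1 | intermediate
30 | 1-{3-[(3-acetyl-2-(benzyloxy)-4,6-dihydroxy-5-methylphenyl)methyl]-2,6-bis(benzyloxy)-4-methoxy-5-methylphenyl}butan-1-one | CCCC(=O)c1c(OCc2ccccc2)c(C)c(OC)c(Cc2c(O)c(C)c(O)c(C(C)=O)c2OCc2ccccc2)c1OCc1ccccc1 | intermediate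
31 | 1-{3-[(3-acetyl-2,4,6-trihydroxy-5-methylphenyl)methyl]-2,6-dihydroxy-4-methoxy-5-methylphenyl}butan-1-one | CCCC(=O)c1c(O)c(C)c(OC)c(Cc2c(O)c(C)c(O)c(C(C)=O)c2O)c1O | target

**Step count and risks**

Total step count: 16. Longest linear sequence: 13 steps (steps 1, 2, 3, 4, 5, 6, 8, 10, 12, 13, 14, 15, 16).

Steps most likely to fail:

1. Step 12. The donor-substituted cyclobutenone may open only at temperatures at which the vinylketene dimerises or acylates the phenol already formed, or the siloxyalkyne may decompose before it is consumed. The fallback gives up the annulation and joins a preformed ring B by electrophilic benzylation; it sets out from 1 and 6 and comes back at 31. Compound 1 would be C-acetylated (AcCl, AlCl3, PhNO2) to 1-(2,4,6-trihydroxy-3-methylphenyl)ethan-1-one F1. Alcohol 6 and F1 would be condensed under acid catalysis (TsOH cat., 1,4-dioxane, rt); ionisation of 6 gives a benzylic cation stabilised by three alkoxy groups, and F1 has a single free ring carbon, so 1-{3-[(3-acetyl-2,4,6-trihydroxy-5-methylphenyl)methyl]-2,6-bis(benzyloxy)-4-methoxy-5-methylphenyl}butan-1-one F2 should result. Hydrogenolysis of F2 (H2, Pd/C, EtOAc–MeOH) would give 31.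

2. Step 8. Transmetalation or coupling may be slow enough for the electron-rich benzylic bromide to ionise and homocouple, and the benzyl alkynyl ether may rearrange sigmatropically before it is used. The fallback carries a thermally robust ethyl alkynyl ether through the cycloaddition and brings in the benzyl group afterwards; it sets out from 7 and comes back at 17. Commercial ethoxyacetylene would be lithiated (n-BuLi, THF, −78 °C) to lithium ethoxyacetylide F3 and moved to zinc (ZnCl2) as (ethoxyethynyl)zinc chloride F4. Coupling with 7 under the palladium catalysis of step 8 should give 1-[2,6-bis(benzyloxy)-3-(3-ethoxyprop-2-yn-1-yl)-4-methoxy-5-methylphenyl]butan-1-one F5. Ketene 16 would add as in step 10 to give 2-{[2,4-bis(benzyloxy)-3-butanoyl-6-methoxy-5-methylphenyl]methyl}-3-ethoxycyclobut-2-en-1-one F6. Acid-catalysed addition–elimination of benzyl alcohol 8 at this vinylogous ester (TsOH cat., benzene, 40 °C, ethanol removed under reduced pressure) would exchange ethoxy for benzyloxy and give 17.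

3. Step 10. Ketene may dimerise or polymerise faster than it adds to the hindered alkyne, and a long reaction time exposes the alkynyl ether to rearrangement and hydrolysis. The fallback uses a more electrophilic ketene made in the flask, followed by reduction; it sets out from 14 and comes back at 17. Dichloroketene (Cl3CCOCl, Zn–Cu couple, Et2O–DME, rt) should add with the same orientation to give 3-(benzyloxy)-2-{[2,4-bis(benzyloxy)-3-butanoyl-6-methoxy-5-methylphenyl]methyl}-4,4-dichlorocyclobut-2-en-1-one F7. Reductive dechlorination of F7 (Zn, AcOH, TMEDA, EtOH, 0 °C) would give 17.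

Further compounds
F1 | step 12 | 1-(2,4,6-trihydroxy-3-methylphenyl)ethan-1-one | CC(=O)c1c(O)c(C)c(O)cc1O
F2 | step 12 | 1-{3-[(3-acetyl-2,4,6-trihydroxy-5-methylphenyl)methyl]-2,6-bis(benzyloxy)-4-methoxy-5-methylphenyl}butan-1-one | CCCC(=O)c1c(OCc2ccccc2)c(C)c(OC)c(Cc2c(O)c(C)c(O)c(C(C)=O)c2O)c1OCc1ccccc1
F3 | step 8 | lithium ethoxyacetylide | [Li]C#COCC
F4 | step 8 | (ethoxyethynyl)zinc chloride | Cl[Zn]C#COCC
F5 | step 8 | 1-[2,6-bis(benzyloxy)-3-(3-ethoxyprop-2-yn-1-yl)-4-methoxy-5-methylphenyl]butan-1-one | CCCC(=O)c1c(OCc2ccccc2)c(C)c(OC)c(CC#COCC)c1OCc1ccccc1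
F6 | step 8 | 2-{[2,4-bis(benzyloxy)-3-butanoyl-6-methoxy-5-methylphenyl]methyl}-3-ethoxycyclobut-2-en-1-one | CCCC(=O)c1c(OCc2ccccc2)c(C)c(OC)c(CC2=C(OCC)CC2=O)c1OCc1ccccc1
F7 | step 10 | 3-(benzyloxy)-2-{[2,4-bis(benzyloxy)-3-butanoyl-6-methoxy-5-methylphenyl]methyl}-4,4-dichlorocyclobut-2-en-1-one | CCCC(=O)c1c(OCc2ccccc2)c(C)c(OC)c(CC2=C(OCc3ccccc3)C(Cl)(Cl)C2=O)c1OCc1ccccc1
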